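Slowness is the first thing to read here: in this flask target sinks from 33.1% at 1.33 h to 13.8% at 10.0 h, while substrate moves from 62.4% to 56.4%. You want to know which entry in the books is paying for that.

- summer: substrate 0.80 M; partner 0.50 equiv; temperature −20 °C; the very flask that is asked about, followed so far
- flask: substrate 0.80 M; partner 0.500 equiv; temperature −20 °C; time 10 h

summer run (percent of the substrate charged)

| time / h | target / % | substrate / % |
|---|---|---|
| 1.33 | 33.1 | 62.4 |
| 4.00 | 24.4 | 59.1 |
| 6.00 | 19.7 | 57.7 |
| 10.0 | 13.8 | 56.4 |

(standard deviation of a reading: 0.5 percentage points)

- ochre: at 10 h raise the temperature by 25 K, then wait 20 h
- red: change nothing and wait 20 h more
- blue: at 10 h take out 90% of the by-product then present, then wait 20 h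
- amber: at 10 h add partner, 100% of the amount charged, then wait 20 h

- additions bring no volume worth counting
- the analysis behind the earlier runs scatters by 0.5 percentage points, standard deviation
- steps under discussion: substrate + partner <-> target + by-product; target <-> isomer of the product
- the earlier runs do not show what temperature does; that part of a forecast is a guess

1. target, in percent of the substrate first charged, at 10 h
2. which option adds most target ("none" when 2 percentage points or less is all one gets) (ochre / red / blue / amber / none)
3. target present, in percent of the substrate first charged, after ochre
4. target present, in percent of the substrate first charged, after red

Keep the books on the partner, the limiting reagent, in percent of the substrate charged. Each mole of substrate lost took one mole of partner and gave one of by-product and one of target or isomer of the product. At 10.0 h the substrate lost, and so the by-product, stands at 43.6%. Of this, target holds 13.8% and isomer of the product, by difference, 29.8%, while free partner is 6.40%. The entries sum to 50.0%, which is the charge, but they close by construction, so this is no check.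

The informative entry is free partner. It falls from 12.4% to 6.40%, about half, while substrate keeps 90.4% of its first reading. Target follows free partner down, so in this flask that is the concentration to watch. The mean over the four readings is 1.75; call this the balance quotient, the reaction quotient of the first step: target times by-product over substrate times free partner. It is a reading, with 0.5 percentage points of scatter on each value, and it stays steady while target falls, so the first step keeps pace with the drain. Turned round at 10.0 h, it returns target as 14.5%, my own figure beside the reading.

The forecast gives 13.8% now, 9% after red and 9% after ochre, and it picks amber: “Amber pulls the equilibrium to about 14 %, and about 15.5 % at 30 h.”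

The simulation gives 13.9% now, 5.35% after red and 20.3% after ochre. The best option is ochre, which adds 6.5 points, while amber changes target by −2.9 points.

    substrate + partner ⇌ target + by-product (K = 1.80, k = 5.91 /M/h, Ea = 52.0 kJ/mol, ΔH = −24.0 kJ/mol)
    target ⇌ isomer of the product (K = 9.80, k = 0.144 /h, Ea = 83.0 kJ/mol, ΔH = −63.0 kJ/mol)
    (constants at −20 °C)

With the return from isomer of the product to target struck out, ochre changes target in this flask by −13 points, where the full scheme has 6.5 points; that return, drawing on the 30.0% of isomer of the product standing at 10.0 h, is one part of why ochre pays. The step between target and isomer of the product, both ways, is also the largest single effect on target at 10.0 h, though not the main reason for the shortfall: this flask holds 13.9% with the step and 37.5% without it. Left cold to 100 h, this flask still obeys the quotient, which asks for 4.30% of target against 4.42% present. In the flask with 2.00 equiv of partner, substrate is the limiting reagent. Its 12.1% of substrate, 56.1% of partner's own charge and 0.703 M of by-product make the quotient ask for 27.1% of target, and that flask computes 27.5%.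

The runs come from a simulation with made-up constants; noise was put on by code.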